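The plan cuts pyranone ring C of the 7-methoxyflavone unit (benzo ring A, anisyl ring B) at C3–C4 and O1–C2. The feature used: carbonyl C4 is attached to C4a, whose neighbour C8a carries O1, so C4 is the formyl carbon and C8a the hydroxyl-bearing carbon of a salicylaldehyde, while C3–C2 with ring B is an aroylmethyl unit. One rhodium-catalysed formyl C–H annulation with a 4-methoxybenzoyl sulfoxonium ylide forms both bonds and ring C. Its precursor is 2-hydroxy-4,6-dimethoxybenzaldehyde bearing at C3 the bridging anisole ring E, which already carries the second chromone (rings D and F) as its 5,7-dibenzyl ether.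

Key step: step 8

Remark: the target has no stereocentre and its SMILES gives no descriptor for the hindered C8–C2' biaryl axis, so this axis is made without control.

Step 1
Reactants: 1 2',4',6'-trihydroxyacetophenone
Product: 2 1-[2,4-bis(benzyloxy)-6-hydroxyphenyl]ethanone
Conditions: BnBr (2.1 equiv), K2CO3, DMF, rt
Reagents that add atoms: benzyl bromide, BrCc1ccccc1
Why: Williamson etherification: the hydroxyl hydrogen-bonded to the acetyl carbonyl is the least nucleophilic, so two equivalents of benzyl bromide should alkylate the other two and leave the chelated 6-OH free.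

Step 2
Reactants: 2 1-[2,4-bis(benzyloxy)-6-hydroxyphenyl]ethanone, 3 2-bromo-4-methoxybenzoic acid
Product: 5 1-[2,4-bis(benzyloxy)-6-hydroxyphenyl]-3-(2-bromo-4-methoxyphenyl)propane-1,3-dione, via acid chloride 4 (not isolated)
Conditions: 3, (COCl)2, cat. DMF, CH2Cl2, rt, evaporate; 2, LiN(SiMe3)2 (3.2 equiv), THF, −78 to −10 °C, then crude 4, −78 °C to rt; aq. HCl
Reagents that add atoms: none
Why: Acid chloride formation followed by Claisen-type C-acylation of the lithium dianion of ketone 2 (the one-flask counterpart of a Baker–Venkataraman rearrangement) should give the diketone directly, the third equivalent of amide base deprotonating the product and so preventing a second acylation.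

Step 3
Reactants: 5 1-[2,4-bis(benzyloxy)-6-hydroxyphenyl]-3-(2-bromo-4-methoxyphenyl)propane-1,3-dione
Product: 6 5,7-bis(benzyloxy)-2-(2-bromo-4-methoxyphenyl)-4H-chromen-4-one
Conditions: cat. H2SO4, AcOH, 60 °C
Reagents that add atoms: none
Why: Acid-catalysed cyclodehydration of an o-hydroxyaryl 1,3-diketone (the closing stage of the Baker–Venkataraman flavone synthesis) should form the pyranone, and the moderate temperature should spare both benzyl ethers.

Step 4
Reactants: 6 5,7-bis(benzyloxy)-2-(2-bromo-4-methoxyphenyl)-4H-chromen-4-one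
Product: 7 5,7-bis(benzyloxy)-2-[4-methoxy-2-(4,4,5,5-tetramethyl-1,3,2-dioxaborolan-2-yl)phenyl]-4H-chromen-4-one
Conditions: B2pin2 (1.5 equiv), PdCl2(dppf) (5 mol%; dppf = 1,1'-bis(diphenylphosphino)ferrocene), KOAc (3 equiv), 1,4-dioxane, 90 °C
Reagents that add atoms: bis(pinacolato)diboron, CC1(C)OB(OC1(C)C)B1OC(C)(C)C(C)(C)O1
Why: Miyaura borylation: oxidative addition of zerovalent palladium into the aryl bromide, activated by the ortho chromonyl group, and acetate-assisted transmetalation with the diboron should give the pinacol boronate without biaryl homocoupling.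

Step 5
Reactants: 8 2-hydroxy-4,6-dimethoxybenzaldehyde
Product: 9 2-hydroxy-3-iodo-4,6-dimethoxybenzaldehyde
Conditions: BnMe3N+ ICl2− (1.05 equiv), CaCO3, CH2Cl2/MeOH, rt
Reagents that add atoms: benzyltrimethylammonium dichloroiodate, C[N+](C)(C)Cc1ccccc1.Cl[I-]Cl
Why: Electrophilic aromatic iodination, which the dichloroiodate should deliver ortho to the chelated phenol (C3, also para to the 6-methoxy group) as with the analogous 2-hydroxy-4,6-dimethoxyacetophenone; the regiochemistry should be verified by an NOE from the remaining ring proton H5 to both methoxy groups before material is committed.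

Step 6
Reactants: 7 5,7-bis(benzyloxy)-2-[4-methoxy-2-(4,4,5,5-tetramethyl-1,3,2-dioxaborolan-2-yl)phenyl]-4H-chromen-4-one, 9 2-hydroxy-3-iodo-4,6-dimethoxybenzaldehyde
Product: 10 3-{2-[5,7-bis(benzyloxy)-4-oxo-4H-chromen-2-yl]-5-methoxyphenyl}-2-hydroxy-4,6-dimethoxybenzaldehyde
Conditions: 7 (1.2 equiv), Pd(OAc)2 (5 mol%), SPhos (10 mol%), K3PO4 (3 equiv), toluene/H2O 10:1, 90 °C
Reagents that add atoms: none
Why: Suzuki–Miyaura coupling: the aryl iodide adds readily to zerovalent palladium and the bulky dialkylbiarylphosphine should carry the tri-ortho-substituted reductive elimination, free phenol and aldehyde being tolerated under aqueous phosphate; the hindered biaryl axis forms without control, and the target specifies none.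

Step 7
Reactants: 11 4-methoxybenzoyl chloride
Product: 12 2-[dimethyl(oxo)-λ6-sulfanylidene]-1-(4-methoxyphenyl)ethan-1-one (dimethylsulfoxonium 4-methoxybenzoylmethylide)
Conditions: Me3S(O)I (3 equiv), KOtBu (3 equiv), THF, reflux; then 11, 0 °C to rt
Reagents that add atoms: trimethylsulfoxonium iodide, C[S+](C)(C)=O.[I-]
Why: Acylation of dimethylsulfoxonium methylide (the Corey–Chaykovsky ylide) by the acid chloride, a second equivalent of methylide deprotonating the acylsulfoxonium salt to the carbonyl-stabilised ylide.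

Step 8
Reactants: 10 3-{2-[5,7-bis(benzyloxy)-4-oxo-4H-chromen-2-yl]-5-methoxyphenyl}-2-hydroxy-4,6-dimethoxybenzaldehyde, 12 2-[dimethyl(oxo)-λ6-sulfanylidene]-1-(4-methoxyphenyl)ethan-1-one
Product: 15 5,7-bis(benzyloxy)-2-{2-[5,7-dimethoxy-2-(4-methoxyphenyl)-4-oxo-4H-chromen-8-yl]-4-methoxyphenyl}-4H-chromen-4-one, via aryl diketone 13 (not isolated), via cyclic hemiketal 14 (not isolated)
Conditions: 12 (1.5 equiv), [(C5Me5)RhCl2]2 (5 mol%), AgSbF6 (20 mol%), AcOH (1 equiv), ClCH2CH2Cl, 80 °C
Reagents that add atoms: none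
Why: AgSbF6 strips chloride from [(C5Me5)RhCl2]2 to give a cationic trivalent rhodium species that binds the phenoxide of 10 and cleaves the adjacent formyl C–H to a five-membered acyl rhodacycle; ylide 12 then coordinates, expels dimethyl sulfoxide to give a rhodium carbene, and migratory insertion of the acyl group followed by protonolysis forms C3–C4 and releases diketone 13. The phenol of 13 adds to the anisyl ketone (6-exo-trig) to give hemiketal 14, whose acid-assisted dehydration completes O1–C2 and closes ring C as the aromatic pyranone. The closest known reaction type is the rhodium-catalysed acylmethylation–annulation of salicylaldehydes with aroyl sulfoxonium ylides to flavones. No stereocentre is created, the hemiketal carbon of 14 being lost on dehydration. The step needs formyl C–H cleavage to win over arene C–H activation and over ketone-directed self-annulation of 12, which chelation through the ortho hydroxyl secures; the sense of ring closure is fixed because this is the only free phenol, the oxygen at the other ortho position (the future C5) being methylated. The nearly neutral medium should leave the benzyl ethers and the preformed chromone (rings D and F) untouched.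

Step 9
Reactants: 15 5,7-bis(benzyloxy)-2-{2-[5,7-dimethoxy-2-(4-methoxyphenyl)-4-oxo-4H-chromen-8-yl]-4-methoxyphenyl}-4H-chromen-4-one
Product: 16 2-{2-[5-hydroxy-7-methoxy-2-(4-methoxyphenyl)-4-oxo-4H-chromen-8-yl]-4-methoxyphenyl}-5,7-dihydroxy-4H-chromen-4-one (CNP0114008.0)
Conditions: BCl3 (8 equiv), pentamethylbenzene (6 equiv), CH2Cl2, −78 to 0 °C; MeOH then aq. work-up
Reagents that add atoms: none
Why: Lewis-acid ether cleavage: BCl3 with pentamethylbenzene as benzyl-cation scavenger removes aryl benzyl ethers, and it demethylates only the methoxy group peri to a chromone carbonyl (C5 of ring A) through a six-membered boron chelate, so the 7-methoxy group and both anisyl ethers should survive.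

Compound list
1 | 2',4',6'-trihydroxyacetophenone | CC(=O)c1c(O)cc(O)cc1O | starting material
2 | 1-[2,4-bis(benzyloxy)-6-hydroxyphenyl]ethanone | CC(=O)c1c(O)cc(OCc2ccccc2)cc1OCc1ccccc1 | intermediate
3 | 2-bromo-4-methoxybenzoic acid | COc1ccc(C(=O)O)c(Br)c1 | starting material
4 | 2-bromo-4-methoxybenzoyl chloride | COc1ccc(C(=O)Cl)c(Br)c1 | intermediate
5 | 1-[2,4-bis(benzyloxy)-6-hydroxyphenyl]-3-(2-bromo-4-methoxyphenyl)propane-1,3-dione | COc1ccc(C(=O)CC(=O)c2c(O)cc(OCc3ccccc3)cc2OCc2ccccc2)c(Br)c1 | intermediate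
6 | 5,7-bis(benzyloxy)-2-(2-bromo-4-methoxyphenyl)-4H-chromen-4-one | COc1ccc(-c2cc(=O)c3c(OCc4ccccc4)cc(OCc4ccccc4)cc3o2)c(Br)c1 | intermediate
7 | 5,7-bis(benzyloxy)-2-[4-methoxy-2-(4,4,5,5-tetramethyl-1,3,2-dioxaborolan-2-yl)phenyl]-4H-chromen-4-one | COc1ccc(-c2cc(=O)c3c(OCc4ccccc4)cc(OCc4ccccc4)cc3o2)c(B2OC(C)(C)C(C)(C)O2)c1 | intermediate
8 | 2-hydroxy-4,6-dimethoxybenzaldehyde | COc1cc(O)c(C=O)c(OC)c1 | starting material
9 | 2-hydroxy-3-iodo-4,6-dimethoxybenzaldehyde | O=Cc1c(OC)cc(OC)c(I)c1O | intermediate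
10 | 3-{2-[5,7-bis(benzyloxy)-4-oxo-4H-chromen-2-yl]-5-methoxyphenyl}-2-hydroxy-4,6-dimethoxybenzaldehyde | O=Cc1c(OC)cc(OC)c(-c2cc(OC)ccc2-c2cc(=O)c3c(OCc4ccccc4)cc(OCc4ccccc4)cc3o2)c1O | intermediate
11 | 4-methoxybenzoyl chloride | COc1ccc(C(Cl)=O)cc1 | starting material
12 | 2-[dimethyl(oxo)-λ6-sulfanylidene]-1-(4-methoxyphenyl)ethan-1-one | COc1ccc(C(=O)C=S(C)(C)=O)cc1 | intermediate
13 | 1-{3-[2-(5,7-bis(benzyloxy)-4-oxo-4H-chromen-2-yl)-5-methoxyphenyl]-2-hydroxy-4,6-dimethoxyphenyl}-3-(4-methoxyphenyl)propane-1,3-dione | COc1ccc(C(=O)CC(=O)c2c(OC)cc(OC)c(-c3cc(OC)ccc3-c3cc(=O)c4c(OCc5ccccc5)cc(OCc5ccccc5)cc4o3)c2O)cc1 | intermediate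
14 | 8-{2-[5,7-bis(benzyloxy)-4-oxo-4H-chromen-2-yl]-5-methoxyphenyl}-2-hydroxy-5,7-dimethoxy-2-(4-methoxyphenyl)-2,3-dihydro-4H-chromen-4-one (racemic at C2, transient) | COc1ccc(C2(O)CC(=O)c3c(OC)cc(OC)c(-c4cc(OC)ccc4-c4cc(=O)c5c(OCc6ccccc6)cc(OCc6ccccc6)cc5o4)c3O2)cc1 | intermediate
15 | 5,7-bis(benzyloxy)-2-{2-[5,7-dimethoxy-2-(4-methoxyphenyl)-4-oxo-4H-chromen-8-yl]-4-methoxyphenyl}-4H-chromen-4-one | COc1ccc(-c2cc(=O)c3c(OC)cc(OC)c(-c4cc(OC)ccc4-c4cc(=O)c5c(OCc6ccccc6)cc(OCc6ccccc6)cc5o4)c3o2)cc1 | intermediate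
16 | 2-{2-[5-hydroxy-7-methoxy-2-(4-methoxyphenyl)-4-oxo-4H-chromen-8-yl]-4-methoxyphenyl}-5,7-dihydroxy-4H-chromen-4-one | COc1ccc(-c2cc(=O)c3c(O)cc(OC)c(-c4cc(OC)ccc4-c4cc(=O)c5c(O)cc(O)cc5o4)c3o2)cc1 | target

Total step count: 9. Longest linear sequence: 7 steps (steps 1, 2, 3, 4, 6, 8, 9 from compound 1).

Steps most likely to fail

Step 8. The phenoxide that must guide rhodium is flanked by the formyl group and the twisted ring E, so formyl C–H cleavage may be slow; the ylide would then be consumed by its own ketone-directed self-annulation, or the acyl rhodium may decarbonylate. The fallback sets out from 10 and returns at 15 by an ynone cyclisation. Lithium (4-methoxyphenyl)acetylide (from 1-ethynyl-4-methoxybenzene and n-BuLi, 3 equiv, THF, −78 °C) should add to the aldehyde and give the racemic propargylic alcohol 5,7-bis(benzyloxy)-2-{2-[2-hydroxy-3-(1-hydroxy-3-(4-methoxyphenyl)prop-2-yn-1-yl)-4,6-dimethoxyphenyl]-4-methoxyphenyl}-4H-chromen-4-one F1. At this temperature the vinylogous-ester carbonyl of the chromone should not compete. MnO2 in CH2Cl2 at rt should oxidise it to the ynone 5,7-bis(benzyloxy)-2-{2-[2-hydroxy-4,6-dimethoxy-3-(3-(4-methoxyphenyl)prop-2-ynoyl)phenyl]-4-methoxyphenyl}-4H-chromen-4-one F2. Et2NH in EtOH at reflux (amine conjugate addition, then 6-endo ring closure by the phenol with loss of the amine) should close ring C to 15.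

Step 6. Protodeboronation of the ortho-chromonyl boronate may outrun transmetalation onto the hindered, phenoxide-bearing arylpalladium species, and the iodide may be reduced instead of coupled. The fallback sets out from 9 and returns at 10 by masking the phenol for the coupling. MOMCl with iPr2NEt in CH2Cl2 should give 3-iodo-4,6-dimethoxy-2-(methoxymethoxy)benzaldehyde F3. Suzuki–Miyaura coupling of this neutral iodide with 7 (Pd(OAc)2, SPhos, K3PO4, toluene/H2O, 90 °C) should give 3-{2-[5,7-bis(benzyloxy)-4-oxo-4H-chromen-2-yl]-5-methoxyphenyl}-4,6-dimethoxy-2-(methoxymethoxy)benzaldehyde F4. HCl in MeOH/THF at 40 °C should then remove the acetal, without touching the benzyl ethers, to give 10.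

Step 9. Cleavage of the unchelated 7-benzyl ether on ring D may stall at the low temperature that keeps demethylation confined to C5 of ring A. Warming risks further demethylation or Friedel–Crafts benzylation of the electron-rich rings. The fallback sets out from 15 and returns at 16 by separating the two deprotections. Hydrogenolysis (H2, 10% Pd/C, palladium on carbon, THF/MeOH, rt) should give 2-{2-[5,7-dimethoxy-2-(4-methoxyphenyl)-4-oxo-4H-chromen-8-yl]-4-methoxyphenyl}-5,7-dihydroxy-4H-chromen-4-one F5. AlCl3 in MeCN at 60 °C should then remove only the methyl group at C5 of ring A, through the aluminium chelate with the C4 carbonyl, to give 16.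

Further compounds
F1 | step 8 | 5,7-bis(benzyloxy)-2-{2-[2-hydroxy-3-(1-hydroxy-3-(4-methoxyphenyl)prop-2-yn-1-yl)-4,6-dimethoxyphenyl]-4-methoxyphenyl}-4H-chromen-4-one (racemic) | OC(C#Cc1ccc(OC)cc1)c1c(OC)cc(OC)c(-c2cc(OC)ccc2-c2cc(=O)c3c(OCc4ccccc4)cc(OCc4ccccc4)cc3o2)c1O
F2 | step 8 | 5,7-bis(benzyloxy)-2-{2-[2-hydroxy-4,6-dimethoxy-3-(3-(4-methoxyphenyl)prop-2-ynoyl)phenyl]-4-methoxyphenyl}-4H-chromen-4-one | O=C(C#Cc1ccc(OC)cc1)c1c(OC)cc(OC)c(-c2cc(OC)ccc2-c2cc(=O)c3c(OCc4ccccc4)cc(OCc4ccccc4)cc3o2)c1O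
F3 | step 6 | 3-iodo-4,6-dimethoxy-2-(methoxymethoxy)benzaldehyde | O=Cc1c(OC)cc(OC)c(I)c1OCOC
F4 | step 6 | 3-{2-[5,7-bis(benzyloxy)-4-oxo-4H-chromen-2-yl]-5-methoxyphenyl}-4,6-dimethoxy-2-(methoxymethoxy)benzaldehyde | O=Cc1c(OC)cc(OC)c(-c2cc(OC)ccc2-c2cc(=O)c3c(OCc4ccccc4)cc(OCc4ccccc4)cc3o2)c1OCOC
F5 | step 9 | 2-{2-[5,7-dimethoxy-2-(4-methoxyphenyl)-4-oxo-4H-chromen-8-yl]-4-methoxyphenyl}-5,7-dihydroxy-4H-chromen-4-one | COc1ccc(-c2cc(=O)c3c(OC)cc(OC)c(-c4cc(OC)ccc4-c4cc(=O)c5c(O)cc(O)cc5o4)c3o2)cc1
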